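**Assumptions (two lines):** (R)-t-BuPHOX is taken to deliver the (R)-ketone 10 in the Pd-catalysed allylation, and the enantiomeric ligand gives the enantiomer. A ketoreductase delivering the (S)-alcohol 18 can be found by panel screening.

## Retrosynthetic overview
1. Fertidin (23) is the p-anisate of jaeschkeanadiol (21). The seven-membered ring is closed last by RCM of diene-diol 20, so the cyclopentane is built first.
2. Diol 20 comes from Red-Al opening of epoxy alcohol 19, which comes from hydroxyl-directed epoxidation of allylic alcohol 18. The carbinol configuration then sets the tertiary i-OH/i-iPr centre and the ring-fusion H.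
3. Alcohol 18 comes from ketoreductase reduction of enone 17, then Weinreb amide 15, then vinyl triflate 12, then α-quaternary ketone 10 (Pd-catalysed asymmetric allylation, first stereocentre).
4. Ketone 10 comes from β-ketoester 9, built from cyclopentanone, acetone, diallyl carbonate and MeI.

## Route

**Step 1**
Reactants: 1 cyclopentanone; 2 acetone
Product: 3 2-(2-hydroxypropan-2-yl)cyclopentan-1-one (racemic)
Conditions: LDA, THF, –78 °C; then acetone; cold aq. NH4Cl
Reagents that add atoms: none (acetone is reactant 2, CC(C)=O)
Why: Crossed lithium-enolate aldol of the pre-formed enolate with acetone. The stereocentre is racemic and is destroyed later.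

**Step 2**
Reactants: 3
Product: 4 2-(propan-2-ylidene)cyclopentan-1-one (may contain the isopropenyl isomer)
Conditions: p-TsOH·H2O (cat.), PhH, reflux, Dean–Stark
Reagents that add atoms: none
Why: Acid-catalysed dehydration of the tertiary β-hydroxy ketone to the conjugated enone. Any isopropenyl isomer converges in step 3.

**Step 3**
Reactants: 4
Product: 5 2-(propan-2-yl)cyclopentan-1-one (racemic)
Conditions: H2 (1 atm), 10% Pd/C, EtOAc, rt
Reagents that add atoms: none (H2 adds only hydrogen)
Why: Catalytic hydrogenation of the enone C=C. The new stereocentre is erased at the triflation in step 7.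

**Step 4**
Reactants: 5; 6 diallyl carbonate
Product: 7 allyl 2-oxo-3-(propan-2-yl)cyclopentane-1-carboxylate (diastereomer mixture)
Conditions: NaH, THF, reflux
Reagents that add atoms: diallyl carbonate, C=CCOC(=O)OCC=C
Why: Claisen-type C-acylation. It is regioselective for the unhindered CH2 side because only that β-ketoester can form a stabilised enolate; acylation at the isopropyl-bearing carbon is reversible.

**Step 5**
Reactants: 7; 8 iodomethane
Product: 9 allyl 1-methyl-2-oxo-3-(propan-2-yl)cyclopentane-1-carboxylate (diastereomer mixture)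
Conditions: MeI, K2CO3, acetone, reflux
Reagents that add atoms: MeI, CI
Why: C-Alkylation of the stabilised enolate (the only acidic site) builds the quaternary β-ketoester.

**Step 6**
Reactants: 9
Product: 10 (2R)-2-methyl-5-(propan-2-yl)-2-(prop-2-en-1-yl)cyclopentan-1-one (C5 epimers, interconvertible)
Conditions: Pd2(dba)3 (2.5 mol%), (R)-t-BuPHOX (6 mol%), THF, 25–40 °C
Reagents that add atoms: none (CO2 is lost)
Why: Decarboxylative asymmetric allylic alkylation (Tsuji–Stoltz). Decarboxylation gives a regiospecific prochiral enolate, and the chiral ligand sets the quaternary carbon (first stereocentre). The C5 epimers are irrelevant because C5 becomes sp2 next.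

**Step 7**
Reactants: 10; 11 N-phenylbis(trifluoromethanesulfonimide)
Product: 12 (5R)-5-methyl-2-(propan-2-yl)-5-(prop-2-en-1-yl)cyclopent-1-en-1-yl triflate
Conditions: KHMDS, THF, –78 °C; then PhNTf2, –78 → 0 °C
Reagents that add atoms: PhNTf2, O=S(=O)(C(F)(F)F)N(c1ccccc1)S(=O)(=O)C(F)(F)F (supplies OTf)
Why: Enolate O-triflation. The only enolisable α-carbon is C5, so it is regiospecific and the epimers converge to one tetrasubstituted triflate. The quaternary centre has no α-H and is untouched.

**Step 8**
Reactants: 12; 13 carbon monoxide; 14 N,O-dimethylhydroxylamine (as HCl salt)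
Product: 15 (5R)-N-methoxy-N,5-dimethyl-2-(propan-2-yl)-5-(prop-2-en-1-yl)cyclopent-1-ene-1-carboxamide
Conditions: Pd(OAc)2, dppf, CO (1–5 atm), Et3N, DMF, 70 °C
Reagents that add atoms: CO, [C-]#[O+]; HN(OMe)Me·HCl, CONC.Cl
Why: Pd-catalysed aminocarbonylation of the enol triflate (Cacchi-type) gives the α,β-unsaturated Weinreb amide. The stereocentre is untouched.

**Step 9**
Reactants: 15; 16 methallylmagnesium chloride (from 3-chloro-2-methylpropene + Mg)
Product: 17 1-[(5R)-5-methyl-2-(propan-2-yl)-5-(prop-2-en-1-yl)cyclopent-1-en-1-yl]-3-methylbut-3-en-1-one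
Conditions: CH2=C(Me)CH2MgCl (2 equiv), THF, –78 → 0 °C; cold aq. NH4Cl
Reagents that add atoms: methallylmagnesium chloride, C=C(C)C[Mg]Cl
Why: Weinreb ketone synthesis via a chelated tetrahedral intermediate, so there is no over-addition. The β,β-disubstituted enamide disfavours 1,4-addition, and the cold quench avoids isomerisation of the β,γ-alkene.

**Step 10**
Reactants: 17
Product: 18 (1S)-1-[(5R)-5-methyl-2-(propan-2-yl)-5-(prop-2-en-1-yl)cyclopent-1-en-1-yl]-3-methylbut-3-en-1-ol
Conditions: ketoreductase (KRED, NADPH-dependent oxidoreductase, selected for (S)), NADP+ (cat.), D-glucose/glucose dehydrogenase, KPi pH 7.0, 20% DMSO, 30 °C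
Reagents that add atoms: none (hydride and proton only)
Why: Enzymatic asymmetric ketone reduction. The enzyme controls the carbinol face (Prelog/anti-Prelog choice by screening), independent of the quaternary centre. Any minor (S)-enantiomer of 17 gives a separable diastereomer, which upgrades ee.

**Step 11**
Reactants: 18
Product: 19 (1S)-1-[(1S,2R,5R)-2-methyl-5-(propan-2-yl)-2-(prop-2-en-1-yl)-6-oxabicyclo[3.1.0]hexan-1-yl]-3-methylbut-3-en-1-ol (epoxide O cis to the angular Me)
Conditions: VO(acac)2 (5 mol%), t-BuOOH (1.2 equiv), CH2Cl2, 0 °C → rt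
Reagents that add atoms: tert-butyl hydroperoxide, CC(C)(C)OO (supplies the epoxide O)
Why: Hydroxyl-directed Sharpless–Michaelson epoxidation delivers O syn to the carbinol O, and much faster than to the isolated alkenes. In the reactive conformer of the (S)-carbinol (H toward the quaternary carbon, minimising A(1,2) strain), the oxygen is delivered to the face cis to the angular methyl. This fixes the configuration of the future i-OH/i-iPr.

**Step 12**
Reactants: 19
Product: 20 (1R,2S,3R)-2-[(1S)-1-hydroxy-3-methylbut-3-en-1-yl]-3-methyl-1-(propan-2-yl)-3-(prop-2-en-1-yl)cyclopentan-1-ol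
Conditions: Red-Al (65% in toluene, 5 equiv), THF, 0 → 65 °C; Rochelle salt work-up
Reagents that add atoms: none (hydride adds only hydrogen)
Why: Finan–Kishi regioselective reductive opening of a 2,3-epoxy alcohol. The alkoxyaluminate delivers hydride to the proximal carbon (C3a) with inversion, so H enters trans to the angular methyl (trans ring fusion). The tertiary alkoxide stays on the epoxide face, giving OH cis to Me and iPr trans to it.

**Step 13**
Reactants: 20
Product: 21 (3R,3aS,4S,8aR)-6,8a-dimethyl-3-(propan-2-yl)-2,3,3a,4,5,8-hexahydro-1H-azulene-3,4-diol (jaeschkeanadiol)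
Conditions: Hoveyda–Grubbs II (5–10 mol%), toluene (2 mM), 60–80 °C
Reagents that add atoms: none (ethylene is lost)
Why: Ring-closing metathesis forms the trisubstituted cycloheptene, with the ring enforcing the cis alkene. No stereocentre is involved, and the free OH groups are tolerated.

**Step 14**
Reactants: 21; 22 p-anisoyl chloride
Product: 23 Fertidin
Conditions: 4-MeOC6H4COCl (1.2 equiv), Et3N, DMAP (cat.), CH2Cl2, 0 °C → rt
Reagents that add atoms: p-anisoyl chloride, COc1ccc(cc1)C(Cl)=O
Why: Chemoselective Schotten–Baumann/DMAP acylation of the unhindered secondary alcohol over the tertiary one, with retention at C4.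

## Compound list
1 | cyclopentanone | O=C1CCCC1 | starting material
2 | acetone | CC(C)=O | starting material
3 | 2-(2-hydroxypropan-2-yl)cyclopentan-1-one (racemic) | O=C1CCCC1C(C)(C)O | intermediate
4 | 2-(propan-2-ylidene)cyclopentan-1-one | O=C1CCCC1=C(C)C | intermediate
5 | 2-(propan-2-yl)cyclopentan-1-one (racemic) | O=C1CCCC1C(C)C | intermediate
6 | diallyl carbonate | C=CCOC(=O)OCC=C | starting material
7 | allyl 2-oxo-3-(propan-2-yl)cyclopentane-1-carboxylate | C=CCOC(=O)C1CCC(C(C)C)C1=O | intermediate
8 | iodomethane | CI | starting material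
9 | allyl 1-methyl-2-oxo-3-(propan-2-yl)cyclopentane-1-carboxylate | C=CCOC(=O)C1(C)CCC(C(C)C)C1=O | intermediate
10 | (2R)-2-methyl-5-(propan-2-yl)-2-(prop-2-en-1-yl)cyclopentan-1-one | C=CC[C@@]1(C)CCC(C(C)C)C1=O | intermediate
11 | N-phenylbis(trifluoromethanesulfonimide) | O=S(=O)(C(F)(F)F)N(c1ccccc1)S(=O)(=O)C(F)(F)F | starting material
12 | (5R)-5-methyl-2-(propan-2-yl)-5-(prop-2-en-1-yl)cyclopent-1-en-1-yl triflate | C=CC[C@@]1(C)CCC(C(C)C)=C1OS(=O)(=O)C(F)(F)F | intermediate
13 | carbon monoxide | [C-]#[O+] | starting material
14 | N,O-dimethylhydroxylamine | CONC | starting material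
15 | Weinreb amide (5R)-N-methoxy-N,5-dimethyl-2-(propan-2-yl)-5-(prop-2-en-1-yl)cyclopent-1-ene-1-carboxamide | C=CC[C@@]1(C)CCC(C(C)C)=C1C(=O)N(C)OC | intermediate
16 | methallylmagnesium chloride | C=C(C)C[Mg]Cl | starting material
17 | 1-[(5R)-5-methyl-2-(propan-2-yl)-5-(prop-2-en-1-yl)cyclopent-1-en-1-yl]-3-methylbut-3-en-1-one | C=CC[C@@]1(C)CCC(C(C)C)=C1C(=O)CC(C)=C | intermediate
18 | (1S)-1-[(5R)-5-methyl-2-(propan-2-yl)-5-(prop-2-en-1-yl)cyclopent-1-en-1-yl]-3-methylbut-3-en-1-ol | C=CC[C@@]1(C)CCC(C(C)C)=C1[C@@H](O)CC(C)=C | intermediate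
19 | epoxy alcohol (1S)-1-[(1S,2R,5R)-2-methyl-5-(propan-2-yl)-2-(prop-2-en-1-yl)-6-oxabicyclo[3.1.0]hexan-1-yl]-3-methylbut-3-en-1-ol | C=CC[C@@]1(C)CC[C@]2(C(C)C)O[C@]12[C@@H](O)CC(C)=C | intermediate
20 | diol (1R,2S,3R)-2-[(1S)-1-hydroxy-3-methylbut-3-en-1-yl]-3-methyl-1-(propan-2-yl)-3-(prop-2-en-1-yl)cyclopentan-1-ol | C=CC[C@@]1(C)CC[C@@](O)(C(C)C)[C@@H]1[C@@H](O)CC(C)=C | intermediate
21 | jaeschkeanadiol (3R,3aS,4S,8aR) | O[C@H]2CC(C)=CC[C@@]3(C)CC[C@@](O)(C(C)C)[C@H]23 | intermediate
22 | p-anisoyl chloride | COc1ccc(cc1)C(Cl)=O | starting material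
23 | Fertidin | COc1ccc(C(=O)O[C@H]2CC(C)=CC[C@@]3(C)CC[C@@](O)(C(C)C)[C@H]23)cc1 | target

## Summary
Total steps: 14. Longest linear sequence: 14 (all steps are linear from cyclopentanone).

**Three steps most likely to fail**
1. **Step 12 (Red-Al opening at the hindered tertiary, neopentyl epoxide carbon).**
   - Fallback: drop the pre-installed isopropyl and run the sequence on the des-isopropyl series, choosing for its allylation the t-BuPHOX antipode that furnishes the required quaternary centre. After RCM, do nucleophilic epoxidation of the resulting enone and SmI2 opening to a β-hydroxy ketone, and separate the ring-fusion epimers. Then oxidise C3 to the ketone and add iPrCeCl2 from the face anti to the methyl.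
2. **Step 11 (face and chemoselectivity of the directed epoxidation).** The V-alkoxide may instead oxidise the carbinol to the enone, or epoxidise on the opposite face.
   - Fallback: use an (R)-selective KRED in step 10 to make the carbinol epimer, then invert C4 at the end by Mitsunobu esterification with p-anisic acid.
3. **Step 8 (Pd aminocarbonylation of the hindered tetrasubstituted triflate).**
   - Fallback: convert ketone 10 to its trisylhydrazone and do a Shapiro reaction to the regiospecific vinyllithium. Quench with DMF to give the enal, add methallylMgCl, and oxidise with MnO2 to reach 17.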